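The data were generated by integration with constants of no real substance; scatter was added.

The ochre question is taken by counting product per catalyst instead of following a rate.

| flask | starting material | free catalyst | time |
|---|---|---|---|
| blue | 0.800 M | 0.0640 M |  |
| teal | 0.800 M | 0.190 M |  |
| grey | 1.20 M | 0.0640 M |  |
| ochre | 2.40 M | 0.190 M | 16 min |

| run | time / min | [product] / M |
|---|---|---|
| blue run | 2.0 | 0.085 |
| blue run | 4.0 | 0.171 |
| blue run | 6.0 | 0.226 |
| blue run | 8.0 | 0.295 |
| blue run | 10 | 0.339 |
| blue run | 12 | 0.404 |
| blue run | 14 | 0.429 |
| blue run | 16 | 0.443 |
| teal run | 2.0 | 0.692 |
| teal run | 4.0 | 0.785 |
| teal run | 6.0 | 0.792 |
| teal run | 8.0 | 0.814 |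
| teal run | 10 | 0.790 |
| teal run | 12 | 0.811 |
| teal run | 14 | 0.793 |
| teal run | 16 | 0.789 |
| grey run | 2.0 | 0.078 |
| grey run | 4.0 | 0.158 |
| grey run | 6.0 | 0.214 |
| grey run | 8.0 | 0.252 |
| grey run | 10 | 0.314 |
| grey run | 12 | 0.382 |
| grey run | 14 | 0.427 |
| grey run | 16 | 0.436 |

(standard deviation of a reading: 0.01 M)

- Overall: starting material -> product, with free catalyst as catalyst.
- Constant volume, constant temperature.
- Readings of a species count what is bound in complexes too.
- An order is taken over about fifteen percent of the charge, up and down.

- the power of [free catalyst] that the first rate follows, about the charge of the blue run; measure it at two percent of starting material made into product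
- the power of [starting material] that the first rate follows, about the charge of the blue run; measure it at two percent of starting material made into product (one fixed amount of product, the same in the runs compared)
- product in the ochre run at 16 min, as a share of the starting material charged

In the blue run, the last two readings differ by 0.0140 M, close to the scatter of 0.01 M, while 0.357 M of the charge has not become product. The turnover number, product made per free catalyst charged by 16 min in the blue run, is 6.92. Multiplying it by the catalyst charged and dividing by the starting material charged folds a flask's givens into one number, its reach: the share of that flask's charge reached at this turnover number.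

The reach is held against two runs. For the grey run it is 36.9%, and the last grey reading is 36.3% of its charge. For the teal run it is 164%, above the whole charge, which makes starting material the limiting reagent there, and the last teal reading is 98.6%.

But the reach holds no clock, and the blue readings may still be creeping upward at 16 min. For the ochre run the reach is 54.8%, and this reckoning commits to that share while treating it as a low figure.

The forecast stands higher: 93%, within 62% to 100%, with “I expect near completion, with a low-side risk”. It puts the order in free catalyst at 2 and in starting material at 0.

    free catalyst + starting material ⇌ catalyst-substrate complex, settled at all times (17.20 /M)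
    catalyst-substrate complex + free catalyst → product + 2 free catalyst (44.46 /M/min)
    free catalyst + product → spent catalyst + product (0.4254 /M/min)
    2 starting material ⇌ idle substrate dimer, settled at all times (19.30 /M)

The ochre run gives 69.0% at 16 min. About the charge of the blue run, the first rate follows free catalyst with order 2.0 and starting material with order −0.22. That share lies 14 percentage points above the reach. The teal run, with the same catalyst charge as the ochre run, has an early rate 9.0 times that of the blue run. Counted per catalyst charged, the ochre run has made 8.71 by 16 min, more than the 6.92 of the blue run at the same time.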